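Numbering: calamenene is 1,6-dimethyl-4-(propan-2-yl)tetralin. In each half C1 holds CH3, C4 holds iPr, C4a and C8a are the fusion carbons and C8 holds OH. Unit A is bonded through C7 and unit B (primed) through C5'.
Enabling feature: in aromatic ring A the hydroxylated carbon C8 is flanked by C7, which holds unit B, and by the fusion carbon C8a, while C7–C6–C5–C4a–C8a is one unbroken five-carbon path. C8 and its oxygen can therefore enter together as carbon monoxide bridging the two ends of a pentadienyl unit.
Cuts: first the two O-protecting groups, then C7–C8 and C8–C8a at once (CO out, leaving a 1-aryl-2,4-pentadienyl acetate). Next comes C7–C5' (aryllithium plus dienal, so the crowded biaryl bond is first made as an sp3–sp2 bond), then C5–C4a (Heck). Unit B is cut the same way at C7'–C8' and C8'–C8a' and leads back to the same dienal.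
Forward: both saturated rings are bought as commercial (+)-menthone. The benzene ring of unit B is closed first (step 5), armed at C5' (steps 6 and 7) and joined to a second portion of the dienal (step 8). Ring A is closed last (step 9) and both phenols are freed (step 10).
Stereochemistry: C1/C4 and C1'/C4' (each 1S,4R, trans) are C5/C2 of (2R,5S)-menthone and are carried through unchanged. C4 is at risk only as the α-carbon of menthone (kinetic enolisation goes away from it), and C1 only as the vinylogous ε-position of the dienal (no strong base or secondary amine meets it). The C7 carbinol centre is transient.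

Key step: step 9

Assumption: the SMILES fixes four stereocentres and gives no sense for the hindered C7–C5' axis, so the route aims at (1S,4R,1'S,4'R); if two atropisomers arise they are separated by chromatography at the key-step product or at the target.

Step 1
Reactants: 1 (+)-menthone, (2R,5S)-5-methyl-2-(propan-2-yl)cyclohexan-1-one
Product: 3 (3S,6R)-3-methyl-6-(propan-2-yl)cyclohex-1-en-1-yl trifluoromethanesulfonate (menthenyl triflate), via lithium enolate 2 (not isolated)
Conditions: LiN(iPr)2, THF, −78 °C; PhNTf2, −78 °C → rt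
Reagents that add atoms: N-phenylbis(trifluoromethanesulfonimide), O=S(=O)(N(c1ccccc1)S(=O)(=O)C(F)(F)F)C(F)(F)F
Why: Kinetic enolate formation and O-triflation (enol triflate synthesis): the bulky amide base removes a proton from the free C6 methylene and not the hindered C2–H next to the isopropyl group, so the alkene points toward the methyl-bearing carbon and no stereocentre is disturbed or created.

Step 2
Reactants: 3 menthenyl triflate; 4 methacrolein (2-methylprop-2-enal)
Product: 5 (2E)-2-methyl-3-[(3S,6R)-3-methyl-6-(propan-2-yl)cyclohex-1-en-1-yl]prop-2-enal (dienal)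
Conditions: Pd(OAc)2 (5 mol %), PPh3 (10 mol %), Et3N, BHT (trace), DMF, 70 °C
Reagents that add atoms: none
Why: Mizoroki–Heck vinylation of an enol triflate with an electron-poor alkene: the alkenylpalladium adds to the CH2 end of 4 and syn β-hydride elimination from the new allylic CH2 gives the conjugated dienal, E because ring and formyl group lie anti in the eliminating conformer, while Et3N is too weak a base to touch the vinylogous C–H at the methyl-bearing centre.

Step 3
Reactants: 5 dienal
Product: 6 (2E)-2-methyl-3-[(3S,6R)-3-methyl-6-(propan-2-yl)cyclohex-1-en-1-yl]prop-2-en-1-ol (dienol)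
Conditions: NaBH4, CeCl3·7H2O, MeOH, 0 °C
Reagents that add atoms: none
Why: Luche reduction: the cerium-modified borohydride attacks only the aldehyde carbon (1,2-selectivity), the diene stays in place and no stereocentre is formed.

Step 4
Reactants: 6 dienol
Product: 7 (2E)-2-methyl-3-[(3S,6R)-3-methyl-6-(propan-2-yl)cyclohex-1-en-1-yl]prop-2-en-1-yl acetate (primary dienyl acetate)
Conditions: Ac2O, DMAP (cat.), pyridine, rt
Reagents that add atoms: acetic anhydride, CC(=O)OC(C)=O
Why: DMAP-catalysed O-acylation of a primary allylic alcohol installs the leaving group for palladium without touching the diene.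

Step 5
Reactants: 7 primary dienyl acetate; 8 carbon monoxide
Product: 12 (1S,4R)-8-acetoxycalamenene [(5R,8S)-3,8-dimethyl-5-(propan-2-yl)-5,6,7,8-tetrahydronaphthalen-1-yl acetate], via dienylketene 9 (not isolated), via cyclohexadienone 10 (not isolated), via 8-hydroxycalamenene 11 (not isolated)
Conditions: PdCl2(PPh3)2 (5 mol %), CO (60 atm), Ac2O, Et3N, toluene, 150 °C (autoclave)
Reagents that add atoms: acetic anhydride, CC(=O)OC(C)=O
Why: Palladium-catalysed cyclocarbonylation of a primary 2,4-pentadienyl acetate, a known route to aryl acetates: zerovalent palladium ionises the acetate, CO inserts at the unhindered CH2 terminus (future C7), loss of acetic acid gives ketene 9, 6π-electrocyclisation onto the ring alkene gives 10, and enolisation to 11 and acetylation follow, with C1 and C4 as untouched spectators.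

Step 6
Reactants: 12 (1S,4R)-8-acetoxycalamenene
Product: 14 (1S,4R)-8-methoxycalamenene, via potassium phenoxide 13 (not isolated)
Conditions: KOH (powder), DMSO, rt; then MeI, rt
Reagents that add atoms: iodomethane, CI
Why: Saponification of the aryl acetate and Williamson etherification of the phenoxide in one flask; the methyl ether is chosen because it survives n-BuLi in step 8 and the hot Ac2O/Et3N medium of step 9.

Step 7
Reactants: 14 (1S,4R)-8-methoxycalamenene
Product: 15 (1S,4R)-5-bromo-8-methoxycalamenene
Conditions: NBS, MeCN, 0 °C → rt, dark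
Reagents that add atoms: N-bromosuccinimide, O=C1CCC(=O)N1Br
Why: Electrophilic aromatic bromination with NBS in MeCN is para-selective for anisoles, and here C5 is para to OMe and ortho to the C6 methyl group, whereas the only other free position, C7, is screened by the O-methyl group that the peri C1 methyl pushes toward it.

Step 8
Reactants: 15 (1S,4R)-5-bromo-8-methoxycalamenene; 5 dienal
Product: 18 (2E)-1-[(1'S,4'R)-8'-methoxycalamenen-5'-yl]-2-methyl-3-[(3S,6R)-3-methyl-6-(propan-2-yl)cyclohex-1-en-1-yl]prop-2-en-1-yl acetate (secondary pentadienyl acetate; both carbinol epimers), via aryllithium 16 (not isolated), via lithium alkoxide 17 (not isolated)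
Conditions: n-BuLi, THF, −78 °C; 5, −78 → 0 °C; Ac2O, 0 °C → rt; chromatography on Et3N-washed silica
Reagents that add atoms: acetic anhydride, CC(=O)OC(C)=O
Why: Bromine–lithium exchange, 1,2-addition of the aryllithium to the enal and O-acetylation of the alkoxide in the same flask form the C7–C5' bond while C7 is still sp3 and far less crowded than in a biaryl coupling; the new carbinol centre arises without control and both epimers are used, since C7 becomes sp2 in step 9.

Step 9
Reactants: 18 secondary pentadienyl acetate; 8 carbon monoxide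
Product: 22 (1S,4R)-8-acetoxy-7-[(1'S,4'R)-8'-methoxycalamenen-5'-yl]calamenene (ring A acetate and unit B methyl ether of the target), via dienylketene 19 (not isolated), via cyclohexadienone 20 (not isolated), via ring A phenol 21 (not isolated)
Conditions: PdCl2(PPh3)2 (10 mol %), CO (70 atm), Ac2O, Et3N, toluene, 150 °C (autoclave)
Reagents that add atoms: acetic anhydride, CC(=O)OC(C)=O
Why: Proposed new method: zerovalent palladium, formed from PdCl2(PPh3)2 under CO and Et3N, ionises the allylic and benzylic C7 acetate to an η3-pentadienyl complex whose η3–η1–η3 shifts erase the carbinol configuration and bring the C5=C6 unit into the cisoid form (eased by the C6 methyl group on the central allyl carbon), CO inserts into the Pd–C7 bond, and Et3N removes C7–H from the acyl palladium or its mixed anhydride to give dienylketene 19. Ring A, the only ring formed, then closes by a thermal disrotatory 6π-electrocyclisation that joins the ketene carbon C8 to C8a of the menthene alkene (six-membered carbocycle 20), after which loss of C8a–H by enolisation gives phenol 21 and Ac2O fixes it as acetate 22, which keeps free phenol away from the catalyst. The closest known reaction type is the palladium-catalysed cyclocarbonylation of primary 2,4-pentadienyl and cinnamyl acetates to aryl acetates (as in step 5), backed by the Ac2O-induced cyclisation of 3,5-dienoic acids to aryl acetates; what has not been shown is a secondary terminus that carries a di-ortho-substituted aryl group. No stereocentre is created and C1, C4, C1' and C4' are spectators; the C7–C5' bond turns into a hindered biaryl axis whose sense can be biased only by the neighbouring C4' isopropyl and C1 methyl groups. The step needs carbonylation to outrun β-hydride loss and needs the acyl group at an end of the five-carbon chain: palladium on C7 has no β-hydrogen at all, only palladium on C8a has one (C1–H), and high CO pressure favours the acyl path. An acyl group at C5 cannot close a ring and decarbonylates again, whereas one at C8a would lead through the isomeric dienylketene to the same bonds C7–C8 and C8–C8a, so both productive channels end in 22.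

Step 10
Reactants: 22 ring A acetate and unit B methyl ether of the target
Product: 24 (1S,4R)-7-[(1'S,4'R)-8'-hydroxycalamenen-5'-yl]calamenen-8-ol (target CNP0145304.1), via disodium bisphenoxide 23 (not isolated)
Conditions: NaSEt, DMF, 130 °C, argon; aq HCl work-up
Reagents that add atoms: none
Why: Thiolate-mediated deprotection: ethanethiolate takes the acetyl group by acyl transfer and the O-methyl group by SN2 attack at carbon, under basic, non-oxidising conditions that leave the benzylic stereocentres and the biaryl bond alone.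

Compound list
1 | (+)-menthone, (2R,5S)-5-methyl-2-(propan-2-yl)cyclohexan-1-one | O=C1C[C@@H](C)CC[C@@H]1C(C)C | starting material
2 | lithium (3S,6R)-3-methyl-6-(propan-2-yl)cyclohex-1-en-1-olate | [Li+].[O-]C1=C[C@@H](C)CC[C@@H]1C(C)C | intermediate
3 | (3S,6R)-3-methyl-6-(propan-2-yl)cyclohex-1-en-1-yl trifluoromethanesulfonate | O=S(=O)(OC1=C[C@@H](C)CC[C@@H]1C(C)C)C(F)(F)F | intermediate
4 | methacrolein | CC(=C)C=O | starting material
5 | (2E)-2-methyl-3-[(3S,6R)-3-methyl-6-(propan-2-yl)cyclohex-1-en-1-yl]prop-2-enal | O=C/C(C)=C/C1=C[C@@H](C)CC[C@@H]1C(C)C | intermediate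
6 | (2E)-2-methyl-3-[(3S,6R)-3-methyl-6-(propan-2-yl)cyclohex-1-en-1-yl]prop-2-en-1-ol | OC/C(C)=C/C1=C[C@@H](C)CC[C@@H]1C(C)C | intermediate
7 | (2E)-2-methyl-3-[(3S,6R)-3-methyl-6-(propan-2-yl)cyclohex-1-en-1-yl]prop-2-en-1-yl acetate | CC(=O)OC/C(C)=C/C1=C[C@@H](C)CC[C@@H]1C(C)C | intermediate
8 | carbon monoxide | [C-]#[O+] | starting material
9 | (3Z)-3-methyl-4-[(3S,6R)-3-methyl-6-(propan-2-yl)cyclohex-1-en-1-yl]buta-1,3-dien-1-one (dienylketene) | O=C=C/C(C)=C\C1=C[C@@H](C)CC[C@@H]1C(C)C | intermediate
10 | (5R,8S)-3,8-dimethyl-5-(propan-2-yl)-6,7,8,8a-tetrahydronaphthalen-1(5H)-one, the 8a-H keto tautomer of 11, C8a unassigned | O=C1C=C(C)C=C2C1[C@@H](C)CC[C@@H]2C(C)C | intermediate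
11 | (1S,4R)-8-hydroxycalamenene | Oc1cc(C)cc2c1[C@@H](C)CC[C@@H]2C(C)C | intermediate
12 | (1S,4R)-8-acetoxycalamenene | CC(=O)Oc1cc(C)cc2c1[C@@H](C)CC[C@@H]2C(C)C | intermediate
13 | potassium salt of (1S,4R)-8-hydroxycalamenene | [K+].[O-]c1cc(C)cc2c1[C@@H](C)CC[C@@H]2C(C)C | intermediate
14 | (1S,4R)-8-methoxycalamenene | COc1cc(C)cc2c1[C@@H](C)CC[C@@H]2C(C)C | intermediate
15 | (1S,4R)-5-bromo-8-methoxycalamenene | COc1cc(C)c(Br)c2c1[C@@H](C)CC[C@@H]2C(C)C | intermediate
16 | (1S,4R)-5-lithio-8-methoxycalamenene | COc1cc(C)c([Li])c2c1[C@@H](C)CC[C@@H]2C(C)C | intermediate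
17 | lithium alkoxide of the C7 carbinol (both epimers), E alkene | [Li+].[O-]C(/C(C)=C/C1=C[C@@H](C)CC[C@@H]1C(C)C)c1c(C)cc(OC)c2c1[C@@H](C(C)C)CC[C@@H]2C | intermediate
18 | (2E)-1-[(1'S,4'R)-8'-methoxycalamenen-5'-yl]-2-methyl-3-[(3S,6R)-3-methyl-6-(propan-2-yl)cyclohex-1-en-1-yl]prop-2-en-1-yl acetate (both carbinol epimers) | CC(=O)OC(/C(C)=C/C1=C[C@@H](C)CC[C@@H]1C(C)C)c1c(C)cc(OC)c2c1[C@@H](C(C)C)CC[C@@H]2C | intermediate
19 | (3Z)-2-[(1'S,4'R)-8'-methoxycalamenen-5'-yl]-3-methyl-4-[(3S,6R)-3-methyl-6-(propan-2-yl)cyclohex-1-en-1-yl]buta-1,3-dien-1-one (dienylketene) | O=C=C(/C(C)=C\C1=C[C@@H](C)CC[C@@H]1C(C)C)c1c(C)cc(OC)c2c1[C@@H](C(C)C)CC[C@@H]2C | intermediate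
20 | 8a-H keto tautomer of 21 (cyclohexa-2,4-dienone, C8a unassigned) | O=C1C(c3c(C)cc(OC)c4c3[C@@H](C(C)C)CC[C@@H]4C)=C(C)C=C2C1[C@@H](C)CC[C@@H]2C(C)C | intermediate
21 | (1S,4R)-7-[(1'S,4'R)-8'-methoxycalamenen-5'-yl]calamenen-8-ol | Cc1cc2c(c(O)c1-c1c(C)cc(OC)c3c1[C@@H](C(C)C)CC[C@@H]3C)[C@@H](C)CC[C@@H]2C(C)C | intermediate
22 | (1S,4R)-8-acetoxy-7-[(1'S,4'R)-8'-methoxycalamenen-5'-yl]calamenene | Cc1cc2c(c(OC(C)=O)c1-c1c(C)cc(OC)c3c1[C@@H](C(C)C)CC[C@@H]3C)[C@@H](C)CC[C@@H]2C(C)C | intermediate
23 | disodium salt of 24 | [Na+].[Na+].Cc1cc2c(c([O-])c1-c1c(C)cc([O-])c3c1[C@@H](C(C)C)CC[C@@H]3C)[C@@H](C)CC[C@@H]2C(C)C | intermediate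
24 | (1S,4R)-7-[(1'S,4'R)-8'-hydroxycalamenen-5'-yl]calamenen-8-ol, CNP0145304.1 | Cc1cc2c(c(O)c1-c1c(C)cc(O)c3c1[C@@H](C(C)C)CC[C@@H]3C)[C@@H](C)CC[C@@H]2C(C)C | target

Total step count: 10.
Longest linear sequence: 10 steps (1 → 3 → 5 → 6 → 7 → 12 → 14 → 15 → 18 → 22 → 24). Dienal 5 enters a second time in step 8.

Steps most likely to fail

1. Step 9 (the labelled step).
- **Risk:** Carbonylation at the crowded chain ends may be too slow. β-Hydride loss through C1–H (with erosion of C1), migration of the acetate along the dienyl chain or plain thermal elimination would then use up the substrate.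
- **Fallback:** This uses known chemistry and joins two finished aromatic halves. It sets out from 14 and 15 and comes back at 23.
- Directed ortho-lithiation of 14 at C7, the only free position next to OMe (n-BuLi, TMEDA, Et2O, 0 °C → rt), should give (1S,4R)-7-lithio-8-methoxycalamenene F1.
- ZnCl2 converts it into the arylzinc chloride F2.
- Negishi coupling with bromide 15 (Pd2(dba)3, RuPhos, THF/NMP, 100 °C), a reaction type established for biaryls with four ortho substituents, should give the bis(methyl ether) of the target F3.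
- NaSEt in DMF under the conditions of step 10 cleaves both ethers to bisphenoxide 23, and acid gives 24.

2. Step 2.
- **Risk:** Methacrolein may polymerise at the reaction temperature, β-hydride elimination may go toward the methyl group instead of the allylic CH2, and insertion next to the isopropyl group may be slow.
- **Fallback:** This sets out from 3 and comes back at 5. The C5–C4a bond is made by carbonylation and the C5=C6 bond by olefination.
- Reductive carbonylation of 3 (Pd(PPh3)4, LiCl, CO 3 atm, Bu3SnH added slowly, THF, 50 °C) should give (3S,6R)-3-methyl-6-(propan-2-yl)cyclohex-1-ene-1-carbaldehyde F4.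
- Wittig olefination with the stabilised ylide Ph3P=C(CH3)CHO (toluene, reflux) should give the (E)-dienal 5.

3. Step 8.
- **Risk:** 1,2-Addition of the di-ortho-substituted aryllithium may be sluggish, 5 may be deprotonated at its vinylogous C–H, and the doubly activated acetate may ionise during isolation.
- **Fallback:** The polarity is reversed. It sets out from 15 and 3 and comes back at 17.
- Aryllithium 16, made as in step 8, is quenched with DMF to give (1S,4R)-8-methoxycalamenene-5-carbaldehyde F5.
- Sonogashira coupling of 3 with propyne (PdCl2(PPh3)2, CuI, Et3N, DMF, rt) should give (3S,6R)-3-methyl-6-(propan-2-yl)-1-(prop-1-yn-1-yl)cyclohex-1-ene F6.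
- syn-Hydrozirconation with Cp2ZrHCl places the metal next to the small methyl group and gives the alkenylzirconocene chloride F7.
- I2 turns it with retention into the (E)-alkenyl iodide F8, and t-BuLi (THF, −78 °C) gives the slim alkenyllithium F9.
- F9 adds to F5 to give lithium alkoxide 17, and Ac2O in the same flask then gives 18 as in step 8.

Further compounds
F1 | step 9 | (1S,4R)-7-lithio-8-methoxycalamenene | [Li]c1c(C)cc2c(c1OC)[C@@H](C)CC[C@@H]2C(C)C
F2 | step 9 | [(1S,4R)-8-methoxycalamenen-7-yl]zinc chloride | Cl[Zn]c1c(C)cc2c(c1OC)[C@@H](C)CC[C@@H]2C(C)C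
F3 | step 9 | (1S,4R)-8-methoxy-7-[(1'S,4'R)-8'-methoxycalamenen-5'-yl]calamenene, bis(methyl ether) of the target | Cc1cc2c(c(OC)c1-c1c(C)cc(OC)c3c1[C@@H](C(C)C)CC[C@@H]3C)[C@@H](C)CC[C@@H]2C(C)C
F4 | step 2 | (3S,6R)-3-methyl-6-(propan-2-yl)cyclohex-1-ene-1-carbaldehyde | O=CC1=C[C@@H](C)CC[C@@H]1C(C)C
F5 | step 8 | (1S,4R)-8-methoxycalamenene-5-carbaldehyde | O=Cc1c(C)cc(OC)c2c1[C@@H](C(C)C)CC[C@@H]2C
F6 | step 8 | (3S,6R)-3-methyl-6-(propan-2-yl)-1-(prop-1-yn-1-yl)cyclohex-1-ene | CC#CC1=C[C@@H](C)CC[C@@H]1C(C)C
F7 | step 8 | chlorobis(cyclopentadienyl)[(1E)-1-[(3S,6R)-3-methyl-6-(propan-2-yl)cyclohex-1-en-1-yl]prop-1-en-2-yl]zirconium | Cl[Zr](/C(C)=C/C1=C[C@@H](C)CC[C@@H]1C(C)C)(C1C=CC=C1)C1C=CC=C1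
F8 | step 8 | (3S,6R)-1-[(1E)-2-iodoprop-1-en-1-yl]-3-methyl-6-(propan-2-yl)cyclohex-1-ene | I/C(C)=C/C1=C[C@@H](C)CC[C@@H]1C(C)C
F9 | step 8 | (1Z)-1-[(3S,6R)-3-methyl-6-(propan-2-yl)cyclohex-1-en-1-yl]prop-1-en-2-yllithium | [Li]/C(C)=C/C1=C[C@@H](C)CC[C@@H]1C(C)C
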